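Positions are given in halimane numbering: ring A = C1–C5 and C10, ring B = C5–C10, chain C11–C15, C2 ketone, C1=C10 alkene, ester and methyl on C4, methyls on C8, C9 and C13.

## The problem

The target is a halim-1(10)-en-2-one. Ring A is a cyclohexenone whose C1=C10 double bond is exocyclic to ring B, and the quaternary C9 carries a 3-methyl-5-hydroxypentyl chain. Five stereocentres must be set: quaternary C4 (ester and methyl), the adjacent ring-fusion carbon C5, C8, the quaternary C9 next to it, and the remote C13. C4 and C5 are neighbours in ring A, so C4 can control C5. C5 fixes the face of ring A from which C6 departs and can therefore control C9 when ring B is closed onto C10. C8 and C13 sit in an acyclic sector (C13 three bonds from the nearest ring atom) and must be bought as stereodefined building blocks. Both quaternary carbons are flanked by substituted carbons, so bonds to them need reactions that tolerate hindrance. Sensitive points are the γ-hydrogen at C5 of the final enone (base epimerises C5 or moves the alkene to C5=C10), the same drift of the unconjugated C1=C10 alkene under acid or metal hydrides, the methyl ester toward organometallics, and the primary alcohol, which must travel protected. The enabling feature is that C4 and C5 are the β- and α-carbons of a carbonyl placed at C10: C4 is then the ester-bearing β-carbon of a cyclohexenone, C5 is the enolate carbon, and the same C10 carbonyl later becomes the alkenyl triflate from which ring B and the C1=C10 alkene are made.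

## Retrosynthesis

**C15–O and C2=O.** The alcohol of 27 is unmasked last from silyl ether 26 under non-basic conditions, because the enone is base-sensitive at C5. The C2 carbonyl of 26 is cut back to the allylic CH2 of alkene 25. This is preferred over carrying oxygen at C2 from the start, since a second carbonyl in ring A would compete as acceptor and as enolisation site in every earlier step. The forward oxidation must choose C2–H over the tertiary C5–H.

**C11=C12 and C9–C10.** The saturated chain of 25 comes from diene 24 by reduction of the disubstituted C11=C12 alkene only. Cutting C9–C10 of 24 opens ring B to enol triflate 23, an intramolecular Heck precursor. This cut removes a ring and the second quaternary centre at once. The competing ring B cuts (C5–C6, C8–C9) would need a carbanion or cation at a neopentyl position. The forward closure must be 6-exo and must place the C9 methyl on the face of C6.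

**C10–O.** Triflate 23 is the kinetic (C1-side) enol derivative of ketone 21. The forward step needs only deprotonation at the CH2 and not at the hindered C5–H.

**C4–CH3 and C5–C6 (key).** Ketone 21 is cut at both bonds to the C4/C5 pair, giving methyl 3-oxocyclohex-1-ene-1-carboxylate 3, trimethylaluminium 11 and chain iodide 18. Cutting either bond alone would leave a 2-alkyl-3-carbomethoxy-enone (tetrasubstituted acceptor) or a preformed chiral keto ester that must be enolised regioselectively. Cutting both uses the enolate generated by the conjugate addition itself. The precursors are an achiral six-carbon ring, a commodity reagent and an acyclic iodide. The forward reaction must be enantioselective at C4, regioselective for C4 over C5, and trans-selective at C5.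

**C6–I and C11–C12.** Iodide 18 is taken from chloride 17 so that the future leaving group passes inertly through the coupling. 17 is cut at the sp2–sp3 bond C11–C12 into E-vinyl iodide 14 and the alkylzinc 16 derived from iodide 7. A Negishi coupling keeps the alkene geometry and touches neither stereocentre. An olefination at C9=C11 would give a trisubstituted alkene of uncertain geometry.

**C9–CH3 and C9≡C11.** Vinyl iodide 14 comes from iodo alcohol 13, made by carboalumination–iodination of alkynol 10, which fixes the E geometry and the C9 methyl in one step. Alkyne 10 is the one-carbon homologue of lactol 9, from lactone 8. The five-carbon lactone 8 already holds C6–C9 with the C8 methyl and the right oxidation pattern. Shorter chiral-pool pieces would need a carbon added on each side of the stereocentre.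

**C12–I.** Iodide 7 comes from iodo alcohol 6 and iodo ester 5, which is the decarboxylative iodination product of (R)-monomethyl 3-methylglutarate 4. The acid carbon is the one lost, so C13 arrives with the correct sense and the ester becomes C15.

**Ring A acceptor.** Keto ester 3 is the methoxycarbonylation product of enol triflate 2 of cyclohexane-1,3-dione 1.

## Roads not taken

Alternative 1: Ring B closure by the Heck reaction taken as the strategic step. The cut is C9–C10. Forward, zerovalent palladium inserts into a C10 enol triflate of the type of 23, the alkenylpalladium adds 6-exo to the C9=C11 alkene, and β-hydride elimination gives the 1(10),11-diene A1 (the same structure as 24). The merits are real: one catalytic step makes ring B and the second quaternary centre, and the face selectivity can be tuned by the ligand. The three-component step has nothing comparable to offer for C9. The weak point is that this headline leaves open how the C4/C5 pair in the triflate is made, which is the harder half of the molecule. The chosen plan does not reject this closure; it uses it as step 14. What it adds is a one-flask supply of the Heck substrate with C4 and C5 already set.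

Alternative 2: Ring A built by Claisen ring contraction. The cuts are C4–C5 and a temporary O–C1 bond. Forward, soft enolisation and silylation of the δ-lactone malonate A2 gives an endocyclic silyl ketene acetal, and its [3,3] shift through a bicyclic boat gives the acid ester A3. This road is better in two respects. The C2 oxygen and the C1=C10 alkene arrive in place, so no late allylic oxidation is needed. The boat geometry also fixes C5 relative to C4 without relying on an intermolecular alkylation at a hindered enolate. Its weak points for this target are three. C4 arrives as a carboxyl that must be reduced to methyl next to a methyl ester on the same carbon (three to four steps at a neopentyl centre). Ring B with C8 and quaternary C9 must be made beforehand by separate asymmetric chemistry. Two lactone stereocentres and two protecting groups are spent on the way. The chosen plan sets against it a direct C4 methyl, three-fragment convergence and a much shorter sequence.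

Alternative 3: Ring B closed by Claisen contraction of a fused lactone. The cuts are C8–C9 and a temporary O–C6 bond. Forward, the dienyl silyl ketene acetal of fused δ-lactone A4 rearranges to the bicyclic acid A5 with a C6=C7 alkene. Its merit is that C8 and C9 are set together, their relation dictated by the propenyl geometry and the bicyclic transition state. That is a firmer basis for C9 than face selection in a Heck insertion, and the chosen plan has to accept that disadvantage. The weak points are these. The C9 carboxyl must be reduced to methyl at a doubly hindered centre. The enolisation is that of a dienolate conjugated with C1=C10, with regiochemical ambiguity. The C6=C7 alkene must be hydrogenated beside C1=C10. The lactone A4 also needs the C4/C5/C6 triad on ring A, so the C4/C5 problem is still unsolved. The chosen plan wins on length and on installing both quaternary methyls as methyl groups.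

Key step: step 12

Assumption (ligand sense): one enantiomer of phosphoramidite L, the all-like diastereomer from binaphthol and bis(1-phenylethyl)amine, is taken to deliver methyl to the face of 3 that gives (S)-C4; that enantiomer is fixed in a first screen and the route is written for it.
Assumption (material): (3R)-3-methyloxolan-2-one 8 is taken to be purchasable as the single enantiomer.

## Route

Step 1
Reactants: 1 cyclohexane-1,3-dione
Product: 2 3-oxocyclohex-1-en-1-yl trifluoromethanesulfonate
Conditions: Tf2O, pyridine, CH2Cl2, −78 → 0 °C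
Reagents that add atoms: trifluoromethanesulfonic anhydride, O=S(=O)(OS(=O)(=O)C(F)(F)F)C(F)(F)F
Why: O-sulfonylation of the fully enolised, symmetric 1,3-diketone gives a single enol triflate (vinylogous acyl triflate formation).

Step 2
Reactants: 2 3-oxocyclohex-1-en-1-yl trifluoromethanesulfonate
Product: 3 methyl 3-oxocyclohex-1-ene-1-carboxylate
Conditions: CO (1 atm), Pd(OAc)2 (5 mol %), PPh3 (10 mol %), Et3N, MeOH, DMF, 50 °C
Reagents that add atoms: carbon monoxide, [C-]#[O+]; methanol, CO
Why: Palladium-catalysed alkoxycarbonylation of an enol triflate (oxidative addition, CO insertion, methanolysis of the acylpalladium); the enone is untouched.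

Step 3
Reactants: 4 (3R)-5-methoxy-3-methyl-5-oxopentanoic acid [(R)-monomethyl 3-methylglutarate]
Product: 5 methyl (3S)-4-iodo-3-methylbutanoate
Conditions: PhI(OAc)2, I2, cyclohexane, hν (tungsten lamp), reflux
Reagents that add atoms: iodine, II
Why: Suárez iododecarboxylation (Hunsdiecker type): the acyl hypoiodite loses CO2 to a primary radical that is trapped by iodine. The stereocentre is β to the radical and is not touched; the descriptor changes only because CH2I now outranks the ester arm.

Step 4
Reactants: 5 methyl (3S)-4-iodo-3-methylbutanoate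
Product: 6 (3S)-4-iodo-3-methylbutan-1-ol
Conditions: i-Bu2AlH (2.2 equiv), CH2Cl2, −78 → −20 °C; aqueous potassium sodium tartrate
Reagents that add atoms: none
Why: Aluminium hydride reduction of the ester to the primary alcohol; the primary iodide is inert to i-Bu2AlH at low temperature, and the neutral work-up avoids cyclisation to the tetrahydrofuran.

Step 5
Reactants: 6 (3S)-4-iodo-3-methylbutan-1-ol
Product: 7 tert-butyl{[(3S)-4-iodo-3-methylbutyl]oxy}dimethylsilane
Conditions: TBSCl, imidazole, CH2Cl2, 0 °C → rt
Reagents that add atoms: tert-butyldimethylsilyl chloride, CC(C)(C)[Si](C)(C)Cl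
Why: Standard silylation of a primary alcohol; imidazole is too weak a base to trigger intramolecular displacement of iodide.

Step 6
Reactants: 8 (3R)-3-methyloxolan-2-one
Product: 9 (3R)-3-methyloxolan-2-ol (lactol, both anomers)
Conditions: i-Bu2AlH (1.05 equiv), CH2Cl2, −78 °C; aqueous potassium sodium tartrate
Reagents that add atoms: none
Why: Partial reduction of a γ-lactone stops at the stable tetrahedral aluminium hemiacetal at −78 °C and gives the lactol on work-up; the α-centre is not enolised.

Step 7
Reactants: 9 (3R)-3-methyloxolan-2-ol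
Product: 10 (3R)-3-methylpent-4-yn-1-ol
Conditions: MeC(O)C(N2)P(O)(OMe)2 (1.3 equiv), K2CO3, MeOH, 0 °C → rt
Reagents that add atoms: dimethyl (1-diazo-2-oxopropyl)phosphonate, CC(=O)C(=[N+]=[N-])P(=O)(OC)OC
Why: Seyferth–Gilbert homologation in the Ohira–Bestmann form on the open hydroxy-aldehyde tautomer of the lactol (diazoalkene, alkylidene carbene, 1,2-hydrogen shift). The C3 centre is carried over unchanged under the mild carbonate conditions.

Step 8
Reactants: 10 (3R)-3-methylpent-4-yn-1-ol; 11 trimethylaluminium
Product: 13 (3R,4E)-5-iodo-3,4-dimethylpent-4-en-1-ol, via alkenylalane 12 (not isolated)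
Conditions: Me3Al (3 equiv), Cp2ZrCl2 (0.25 equiv), CH2Cl2, 0 °C → rt; then I2, THF, −30 → 0 °C
Reagents that add atoms: iodine, II
Why: Negishi zirconium-catalysed carboalumination: syn addition of CH3–Al across the terminal alkyne with methyl on the internal carbon, then iodinolysis with retention, gives the E-iodoalkene. The hydroxyl travels as its aluminium alkoxide.

Step 9
Reactants: 13 (3R,4E)-5-iodo-3,4-dimethylpent-4-en-1-ol
Product: 14 (1E,3R)-5-chloro-1-iodo-2,3-dimethylpent-1-ene
Conditions: PPh3, N-chlorosuccinimide, CH2Cl2, 0 °C → rt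
Reagents that add atoms: N-chlorosuccinimide, O=C1CCC(=O)N1Cl
Why: Appel-type chlorination of the primary alcohol through the alkoxyphosphonium salt. The chloride is a leaving-group precursor that is inert in the next coupling.

Step 10
Reactants: 7 tert-butyl{[(3S)-4-iodo-3-methylbutyl]oxy}dimethylsilane; 14 (1E,3R)-5-chloro-1-iodo-2,3-dimethylpent-1-ene
Product: 17 tert-butyl{[(3R,5E,7R)-9-chloro-3,6,7-trimethylnon-5-en-1-yl]oxy}dimethylsilane, via alkyllithium 15 (not isolated), via alkylzinc chloride 16 (not isolated)
Conditions: 7, t-BuLi (2.1 equiv), Et2O, −78 °C; ZnCl2, THF, −78 → 0 °C; then 14, Pd(PPh3)4 (5 mol %), THF, rt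
Reagents that add atoms: none
Why: Negishi sp3–sp2 cross-coupling: iodine–lithium exchange, transmetalation to zinc, then coupling at the vinyl iodide with retention of the E geometry. Zerovalent palladium does not insert into the primary chloride under these conditions, and neither stereocentre is involved.

Step 11
Reactants: 17 tert-butyl{[(3R,5E,7R)-9-chloro-3,6,7-trimethylnon-5-en-1-yl]oxy}dimethylsilane
Product: 18 tert-butyl{[(3R,5E,7R)-9-iodo-3,6,7-trimethylnon-5-en-1-yl]oxy}dimethylsilane
Conditions: NaI (5 equiv), butan-2-one, 80 °C, dark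
Reagents that add atoms: sodium iodide, [Na+].[I-]
Why: Finkelstein exchange at an unhindered primary carbon, driven by precipitation of NaCl.

Step 12
Reactants: 3 methyl 3-oxocyclohex-1-ene-1-carboxylate; 11 trimethylaluminium; 18 tert-butyl{[(3R,5E,7R)-9-iodo-3,6,7-trimethylnon-5-en-1-yl]oxy}dimethylsilane
Product: 21 methyl (1S,2R)-2-[(3R,4E,7R)-9-{[tert-butyl(dimethyl)silyl]oxy}-3,4,7-trimethylnon-4-en-1-yl]-1-methyl-3-oxocyclohexane-1-carboxylate, via aluminium enolate 19 (not isolated), via lithium aluminate enolate 20 (not isolated)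
Conditions: 3 (1.5 equiv), Me3Al (1.8 equiv), Cu(O2CC4H3S) (5 mol %), phosphoramidite L (10 mol %, using the enantiomer that gives (S)-C4), Et2O, −30 °C; MeLi (1.8 equiv), −30 → 0 °C; then 18 (1.0 equiv), THF–HMPA, 0 °C → rt
Reagents that add atoms: none
Why: Copper-catalysed asymmetric conjugate addition with enolate alkylation: Me3Al transmetalates to ligand-bound monovalent copper, the methylcopper species forms a π-complex with the C4=C5 bond of 3 and, through a trivalent copper intermediate and reductive elimination, places CH3 on C4. The closest known reaction type is the copper-catalysed addition of alkylaluminium and alkylzinc reagents to β-substituted cyclohexenones and cyclic γ-keto esters with trapping of the metal enolate. No ring is closed; two skeletal bonds (C4–CH3, C5–C6) and two stereocentres are formed. C4 is set by the chiral ligand (reagent control, (S)-C4 required). Addition at C4 and not C5 follows from the ketone, activated by aluminium at oxygen, being the stronger acceptor, and it gives the C5=C10 enolate 19 regiospecifically. MeLi turns 19 into the more nucleophilic aluminate 20, which the unhindered primary iodide 18 alkylates in THF–HMPA before proton exchange can move the enolate. C5 is set by the new C4 centre: in the half-chair enolate the ester, smaller than methyl and aligned with the enolate π system, sits pseudoaxial, so axial attack at C5 comes anti to it and C6 ends trans to the ester and cis to the C4 methyl. The step needs enantioface selectivity at C4, C- over O-alkylation and trans selectivity at C5; the ligand, the soft iodide with the ate enolate, and the C4 substitution pattern respectively provide them.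

Step 13
Reactants: 21 methyl (1S,2R)-2-[(3R,4E,7R)-9-{[tert-butyl(dimethyl)silyl]oxy}-3,4,7-trimethylnon-4-en-1-yl]-1-methyl-3-oxocyclohexane-1-carboxylate
Product: 23 methyl (1S,2R)-2-[(3R,4E,7R)-9-{[tert-butyl(dimethyl)silyl]oxy}-3,4,7-trimethylnon-4-en-1-yl]-1-methyl-3-{[(trifluoromethyl)sulfonyl]oxy}cyclohex-3-ene-1-carboxylate, via potassium enolate 22 (not isolated)
Conditions: KN(SiMe3)2, THF, −78 °C; PhNTf2, −78 → 0 °C
Reagents that add atoms: N-phenylbis(trifluoromethanesulfonimide), O=S(=O)(N(c1ccccc1)S(=O)(=O)C(F)(F)F)C(F)(F)F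
Why: Kinetic enolisation with a bulky amide removes a C1 proton and not the hindered tertiary C5–H next to quaternary C4; O-triflation of the enolate then fixes the C1=C10 position. The ester has no α-hydrogen.

Step 14
Reactants: 23 methyl (1S,2R)-2-[(3R,4E,7R)-9-{[tert-butyl(dimethyl)silyl]oxy}-3,4,7-trimethylnon-4-en-1-yl]-1-methyl-3-{[(trifluoromethyl)sulfonyl]oxy}cyclohex-3-ene-1-carboxylate
Product: 24 methyl (1S,5R,6R,8aS)-5-[(1E,3S)-5-{[tert-butyl(dimethyl)silyl]oxy}-3-methylpent-1-en-1-yl]-1,5,6-trimethyl-1,2,3,5,6,7,8,8a-octahydronaphthalene-1-carboxylate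
Conditions: Pd(OAc)2 (10 mol %), dppp (20 mol %), K2CO3, toluene, 80 °C
Reagents that add atoms: none
Why: Intramolecular Heck reaction in the cationic manifold: oxidative addition at C10, 6-exo-trig syn insertion onto C9 of the trisubstituted alkene, and β-hydride elimination toward C12 (C9 has no hydrogen) give the E C11=C12 alkene. C9 is set by the substrate: C6 leaves C5 on one face of ring A, the three-atom tether can bring C9 to C10 only from that face, and syn insertion then puts the C9 methyl on the tether face and C11 on the H5 face. Carbonate removes the palladium hydride before it can re-add.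

Step 15
Reactants: 24 methyl (1S,5R,6R,8aS)-5-[(1E,3S)-5-{[tert-butyl(dimethyl)silyl]oxy}-3-methylpent-1-en-1-yl]-1,5,6-trimethyl-1,2,3,5,6,7,8,8a-octahydronaphthalene-1-carboxylate
Product: 25 methyl (1S,5S,6R,8aS)-5-[(3R)-5-{[tert-butyl(dimethyl)silyl]oxy}-3-methylpentyl]-1,5,6-trimethyl-1,2,3,5,6,7,8,8a-octahydronaphthalene-1-carboxylate
Conditions: 2-O2NC6H4SO2NHNH2 (excess, in portions), Et3N, CH2Cl2, rt
Reagents that add atoms: none
Why: Diimide reduction: concerted transfer of H2 to the disubstituted C11=C12 alkene, while the trisubstituted C1=C10 alkene between C5 and quaternary C9 is left. No metal hydride is present to move that alkene to C5=C10. The descriptors at C9 and C13 change only through priority changes.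

Step 16
Reactants: 25 methyl (1S,5S,6R,8aS)-5-[(3R)-5-{[tert-butyl(dimethyl)silyl]oxy}-3-methylpentyl]-1,5,6-trimethyl-1,2,3,5,6,7,8,8a-octahydronaphthalene-1-carboxylate
Product: 26 methyl (1S,5S,6R,8aS)-5-[(3R)-5-{[tert-butyl(dimethyl)silyl]oxy}-3-methylpentyl]-1,5,6-trimethyl-3-oxo-1,2,3,5,6,7,8,8a-octahydronaphthalene-1-carboxylate
Conditions: Rh2(C6H10NO)4 (dirhodium tetracaprolactamate, 1 mol %), t-BuOOH (5 equiv), K2CO3, CH2Cl2, rt
Reagents that add atoms: tert-butyl hydroperoxide, CC(C)(C)OO
Why: Rhodium-catalysed allylic oxidation with t-BuOOH (tert-butylperoxyl radical chain): hydrogen is abstracted from the secondary C2–H next to the CH end of the trisubstituted alkene, as in the C7 oxidation of 5-ene steroids, and the mixed peroxide collapses to the enone. C9 has no hydrogen, and the tertiary C5–H is shielded by C4 and cannot lead to a ketone.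

Step 17
Reactants: 26 methyl (1S,5S,6R,8aS)-5-[(3R)-5-{[tert-butyl(dimethyl)silyl]oxy}-3-methylpentyl]-1,5,6-trimethyl-3-oxo-1,2,3,5,6,7,8,8a-octahydronaphthalene-1-carboxylate
Product: 27 methyl (1S,5S,6R,8aS)-5-[(3R)-5-hydroxy-3-methylpentyl]-1,5,6-trimethyl-3-oxo-1,2,3,5,6,7,8,8a-octahydronaphthalene-1-carboxylate (CNP0157174.1)
Conditions: HF·pyridine, THF, 0 °C → rt
Reagents that add atoms: none
Why: Acidic fluoride cleavage of a primary silyl ether; the non-basic medium avoids vinylogous enolisation at C5 of the enone and leaves the methyl ester alone.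

## Compound list

1 | cyclohexane-1,3-dione | O=C1CCCC(=O)C1 | starting material
2 | 3-oxocyclohex-1-en-1-yl trifluoromethanesulfonate | O=C1CCCC(OS(=O)(=O)C(F)(F)F)=C1 | intermediate
3 | methyl 3-oxocyclohex-1-ene-1-carboxylate | COC(=O)C1=CC(=O)CCC1 | intermediate
4 | (3R)-5-methoxy-3-methyl-5-oxopentanoic acid [(R)-monomethyl 3-methylglutarate] | OC(=O)C[C@@H](C)CC(=O)OC | starting material
5 | methyl (3S)-4-iodo-3-methylbutanoate | IC[C@@H](C)CC(=O)OC | intermediate
6 | (3S)-4-iodo-3-methylbutan-1-ol | IC[C@@H](C)CCO | intermediate
7 | tert-butyl{[(3S)-4-iodo-3-methylbutyl]oxy}dimethylsilane | IC[C@@H](C)CCO[Si](C)(C)C(C)(C)C | intermediate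
8 | (3R)-3-methyloxolan-2-one [(R)-α-methyl-γ-butyrolactone] | O=C1[C@H](C)CCO1 | starting material
9 | (3R)-3-methyloxolan-2-ol (lactol, both anomers) | OC1[C@H](C)CCO1 | intermediate
10 | (3R)-3-methylpent-4-yn-1-ol | OCC[C@@H](C)C#C | intermediate
11 | trimethylaluminium | C[Al](C)C | starting material
12 | [(1E,3R)-5-(dimethylalumanyloxy)-2,3-dimethylpent-1-en-1-yl]dimethylalumane (alkenylalane, formed in the flask) | C[Al](C)OCC[C@@H](C)/C(C)=C/[Al](C)C | intermediate
13 | (3R,4E)-5-iodo-3,4-dimethylpent-4-en-1-ol | OCC[C@@H](C)/C(C)=C/I | intermediate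
14 | (1E,3R)-5-chloro-1-iodo-2,3-dimethylpent-1-ene | ClCC[C@@H](C)/C(C)=C/I | intermediate
15 | [(2R)-4-{[tert-butyl(dimethyl)silyl]oxy}-2-methylbutyl]lithium (formed in the flask) | [Li]C[C@@H](C)CCO[Si](C)(C)C(C)(C)C | intermediate
16 | [(2S)-4-{[tert-butyl(dimethyl)silyl]oxy}-2-methylbutyl]zinc chloride (formed in the flask) | Cl[Zn]C[C@@H](C)CCO[Si](C)(C)C(C)(C)C | intermediate
17 | tert-butyl{[(3R,5E,7R)-9-chloro-3,6,7-trimethylnon-5-en-1-yl]oxy}dimethylsilane | ClCC[C@@H](C)/C(C)=C/C[C@@H](C)CCO[Si](C)(C)C(C)(C)C | intermediate
18 | tert-butyl{[(3R,5E,7R)-9-iodo-3,6,7-trimethylnon-5-en-1-yl]oxy}dimethylsilane | ICC[C@@H](C)/C(C)=C/C[C@@H](C)CCO[Si](C)(C)C(C)(C)C | intermediate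
19 | methyl (1S)-3-[(dimethylalumanyl)oxy]-1-methylcyclohex-2-ene-1-carboxylate (aluminium enolate, formed in the flask) | COC(=O)[C@@]1(C)CCCC(O[Al](C)C)=C1 | intermediate
20 | lithium {[(3S)-3-(methoxycarbonyl)-3-methylcyclohex-1-en-1-yl]oxy}trimethylaluminate (formed in the flask) | COC(=O)[C@@]1(C)CCCC(O[Al-](C)(C)C)=C1.[Li+] | intermediate
21 | methyl (1S,2R)-2-[(3R,4E,7R)-9-{[tert-butyl(dimethyl)silyl]oxy}-3,4,7-trimethylnon-4-en-1-yl]-1-methyl-3-oxocyclohexane-1-carboxylate | COC(=O)[C@@]1(C)CCCC(=O)[C@@H]1CC[C@@H](C)/C(C)=C/C[C@@H](C)CCO[Si](C)(C)C(C)(C)C | intermediate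
22 | potassium (5S,6R)-6-[(3R,4E,7R)-9-{[tert-butyl(dimethyl)silyl]oxy}-3,4,7-trimethylnon-4-en-1-yl]-5-(methoxycarbonyl)-5-methylcyclohex-1-en-1-olate (formed in the flask) | COC(=O)[C@@]1(C)CCC=C([O-])[C@@H]1CC[C@@H](C)/C(C)=C/C[C@@H](C)CCO[Si](C)(C)C(C)(C)C.[K+] | intermediate
23 | methyl (1S,2R)-2-[(3R,4E,7R)-9-{[tert-butyl(dimethyl)silyl]oxy}-3,4,7-trimethylnon-4-en-1-yl]-1-methyl-3-{[(trifluoromethyl)sulfonyl]oxy}cyclohex-3-ene-1-carboxylate | COC(=O)[C@@]1(C)CCC=C(OS(=O)(=O)C(F)(F)F)[C@@H]1CC[C@@H](C)/C(C)=C/C[C@@H](C)CCO[Si](C)(C)C(C)(C)C | intermediate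
24 | methyl (1S,5R,6R,8aS)-5-[(1E,3S)-5-{[tert-butyl(dimethyl)silyl]oxy}-3-methylpent-1-en-1-yl]-1,5,6-trimethyl-1,2,3,5,6,7,8,8a-octahydronaphthalene-1-carboxylate | COC(=O)[C@@]1(C)CCC=C2[C@@H]1CC[C@@H](C)[C@]2(C)/C=C/[C@@H](C)CCO[Si](C)(C)C(C)(C)C | intermediate
25 | methyl (1S,5S,6R,8aS)-5-[(3R)-5-{[tert-butyl(dimethyl)silyl]oxy}-3-methylpentyl]-1,5,6-trimethyl-1,2,3,5,6,7,8,8a-octahydronaphthalene-1-carboxylate | COC(=O)[C@@]1(C)CCC=C2[C@@H]1CC[C@@H](C)[C@]2(C)CC[C@@H](C)CCO[Si](C)(C)C(C)(C)C | intermediate
26 | methyl (1S,5S,6R,8aS)-5-[(3R)-5-{[tert-butyl(dimethyl)silyl]oxy}-3-methylpentyl]-1,5,6-trimethyl-3-oxo-1,2,3,5,6,7,8,8a-octahydronaphthalene-1-carboxylate | COC(=O)[C@@]1(C)CC(=O)C=C2[C@@H]1CC[C@@H](C)[C@]2(C)CC[C@@H](C)CCO[Si](C)(C)C(C)(C)C | intermediate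
27 | methyl (1S,5S,6R,8aS)-5-[(3R)-5-hydroxy-3-methylpentyl]-1,5,6-trimethyl-3-oxo-1,2,3,5,6,7,8,8a-octahydronaphthalene-1-carboxylate | COC(=O)[C@@]1(C)CC(=O)C=C2[C@@H]1CC[C@@H](C)[C@]2(C)CC[C@@H](C)CCO | target

## Step count and least certain steps

Total: 17 steps. Longest linear sequence: 12 steps, from lactone 8 (steps 6–17).

**Step 12 (key).** The likely failure is slow C-alkylation of the hindered aluminate enolate by an unactivated iodide. Proton exchange with the product would then move the enolate to the C1 side and lead to over-alkylation or O-alkylation. Facial selectivity at C5 may also be poor, and uncatalysed methyl addition may erode the selectivity at C4. Fallback: it sets out from 3, 11 and 18 and comes back at 21, replacing the alkylation by an aldol addition followed by deoxygenation. Iodide 18 is oxidised with Me3NO in DMSO to the aldehyde (3R,4E,7R)-9-{[tert-butyl(dimethyl)silyl]oxy}-3,4,7-trimethylnon-4-enal F1. Enolate 19, generated as in step 12, adds to F1 (aluminium enolates add to aldehydes readily even at hindered carbon, with the same anti-to-ester approach) to give the β-hydroxy ketone methyl (1S,2S)-2-[(3R,4E,7R)-9-{[tert-butyl(dimethyl)silyl]oxy}-1-hydroxy-3,4,7-trimethylnon-4-en-1-yl]-1-methyl-3-oxocyclohexane-1-carboxylate F2 as a carbinol mixture. 1,1'-Thiocarbonyldiimidazole converts it into the thiocarbonylimidazolide of F2, F3, and Barton–McCombie reduction (Bu3SnH, azobisisobutyronitrile, toluene, 90 °C) removes the oxygen to give 21.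

**Step 14.** The likely failures are insertion from the wrong face of ring A (C9 epimer), competing 7-endo insertion, and re-addition of palladium hydride that walks the C11=C12 alkene toward C13. The role of the C8 methyl in the face selection is not secured by the argument given. Fallback: it sets out from 21 and comes back at 26, closing ring B by a radical conjugate addition instead of a palladium insertion, and it also bypasses steps 15 and 16.
- The kinetic lithium enolate of 21 (LiN(i-Pr)2, −78 °C) is dehydrogenated with N-tert-butylbenzenesulfinimidoyl chloride to the enone methyl (1S,6R)-6-[(3R,4E,7R)-9-{[tert-butyl(dimethyl)silyl]oxy}-3,4,7-trimethylnon-4-en-1-yl]-1-methyl-5-oxocyclohex-3-ene-1-carboxylate F4.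
- Cold alkaline H2O2 gives the 1,2-epoxide of F4, F5.
- Wharton transposition (N2H4·H2O, AcOH, MeOH) gives the allylic alcohol methyl (1S,2S)-2-[(3R,4E,7R)-9-{[tert-butyl(dimethyl)silyl]oxy}-3,4,7-trimethylnon-4-en-1-yl]-5-hydroxy-1-methylcyclohex-3-ene-1-carboxylate F6.
- MnO2 gives the transposed enone methyl (1S,2S)-2-[(3R,4E,7R)-9-{[tert-butyl(dimethyl)silyl]oxy}-3,4,7-trimethylnon-4-en-1-yl]-1-methyl-5-oxocyclohex-3-ene-1-carboxylate F7, whose C10 is now the β-carbon of an enone.
- Hydrogen-atom transfer from an iron hydride (Fe(acac)3, PhSiH3, EtOH, 60 °C) to the trisubstituted alkene gives the tertiary C9 radical, which adds 6-exo to C10 and yields the saturated bicyclic ketone methyl (1S,5S,6R,8aS)-5-[(3R)-5-{[tert-butyl(dimethyl)silyl]oxy}-3-methylpentyl]-1,5,6-trimethyl-3-oxodecahydronaphthalene-1-carboxylate F8.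
- Dehydrogenation with 2-iodoxybenzoic acid in DMSO can only go toward C1=C10, because C4 has no hydrogen, and gives 26.

**Step 16.** The likely failure is hydrogen abstraction at the tertiary allylic C5–H instead of C2–H, leading to oxygenation at C5 or C1 or to alkene migration, and over-oxidation. Fallback: it sets out from 25 and comes back at 26, with the oxygen placed by an epoxide-based sequence of fixed regiochemistry. 3-Chloroperbenzoic acid (NaHCO3) gives the 1,10-epoxide of 25, F9. Phenylselenide (PhSeSePh, NaBH4, EtOH) opens it at the less substituted C1 to the hydroxy selenide F10, which is not isolated. H2O2 oxidation and selenoxide elimination away from the carbinol carbon give the tertiary allylic alcohol (10-hydroxy-1-ene) F11. Pyridinium chlorochromate, (C5H5NH)[CrO3Cl], effects the Babler–Dauben oxidative transposition to 26.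

**Step 7.** The likely failures are epimerisation of the α-methyl centre through enolisation of the open-chain aldehyde in basic methanol, and slow homologation because the closed lactol dominates. Fallback: it sets out from 8 and comes back at 14, avoiding the lactol and basic methanol and bringing in the chloride at the start. Lactone 8 is opened with SOCl2 (cat. ZnCl2) and then MeOH to methyl (2R)-4-chloro-2-methylbutanoate F12. i-Bu2AlH at −78 °C gives (2R)-4-chloro-2-methylbutanal F13. The non-basic Corey–Fuchs olefination (CBr4, PPh3) gives (3R)-1,1-dibromo-5-chloro-3-methylpent-1-ene F14. n-BuLi at −78 °C gives (3R)-5-chloro-3-methylpent-1-yne F15. Carboalumination–iodination as in step 8 then gives 14 directly.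

Further compounds
F1 | step 12 | (3R,4E,7R)-9-{[tert-butyl(dimethyl)silyl]oxy}-3,4,7-trimethylnon-4-enal | O=CC[C@@H](C)/C(C)=C/C[C@@H](C)CCO[Si](C)(C)C(C)(C)C
F2 | step 12 | methyl (1S,2S)-2-[(3R,4E,7R)-9-{[tert-butyl(dimethyl)silyl]oxy}-1-hydroxy-3,4,7-trimethylnon-4-en-1-yl]-1-methyl-3-oxocyclohexane-1-carboxylate (carbinol epimers) | COC(=O)[C@@]1(C)CCCC(=O)[C@@H]1C(O)C[C@@H](C)/C(C)=C/C[C@@H](C)CCO[Si](C)(C)C(C)(C)C
F3 | step 12 | thiocarbonylimidazolide (O-alkyl 1H-imidazole-1-carbothioate) of F2 | COC(=O)[C@@]1(C)CCCC(=O)[C@@H]1C(OC(=S)n2ccnc2)C[C@@H](C)/C(C)=C/C[C@@H](C)CCO[Si](C)(C)C(C)(C)C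
F4 | step 14 | methyl (1S,6R)-6-[(3R,4E,7R)-9-{[tert-butyl(dimethyl)silyl]oxy}-3,4,7-trimethylnon-4-en-1-yl]-1-methyl-5-oxocyclohex-3-ene-1-carboxylate | COC(=O)[C@@]1(C)CC=CC(=O)[C@@H]1CC[C@@H](C)/C(C)=C/C[C@@H](C)CCO[Si](C)(C)C(C)(C)C
F5 | step 14 | 1,2-epoxide of F4 (oxirane on C1 and C2, ketone at C10) | COC(=O)[C@@]1(C)CC2OC2C(=O)[C@@H]1CC[C@@H](C)/C(C)=C/C[C@@H](C)CCO[Si](C)(C)C(C)(C)C
F6 | step 14 | methyl (1S,2S)-2-[(3R,4E,7R)-9-{[tert-butyl(dimethyl)silyl]oxy}-3,4,7-trimethylnon-4-en-1-yl]-5-hydroxy-1-methylcyclohex-3-ene-1-carboxylate (carbinol epimers) | COC(=O)[C@@]1(C)CC(O)C=C[C@@H]1CC[C@@H](C)/C(C)=C/C[C@@H](C)CCO[Si](C)(C)C(C)(C)C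
F7 | step 14 | methyl (1S,2S)-2-[(3R,4E,7R)-9-{[tert-butyl(dimethyl)silyl]oxy}-3,4,7-trimethylnon-4-en-1-yl]-1-methyl-5-oxocyclohex-3-ene-1-carboxylate | COC(=O)[C@@]1(C)CC(=O)C=C[C@@H]1CC[C@@H](C)/C(C)=C/C[C@@H](C)CCO[Si](C)(C)C(C)(C)C
F8 | step 14 | methyl (1S,5S,6R,8aS)-5-[(3R)-5-{[tert-butyl(dimethyl)silyl]oxy}-3-methylpentyl]-1,5,6-trimethyl-3-oxodecahydronaphthalene-1-carboxylate (C4a epimers) | COC(=O)[C@@]1(C)CC(=O)CC2[C@@H]1CC[C@@H](C)[C@]2(C)CC[C@@H](C)CCO[Si](C)(C)C(C)(C)C
F9 | step 16 | 1,10-epoxide of 25 (oxirane on C1 and C10) | COC(=O)[C@@]1(C)CCC2OC23[C@@H]1CC[C@@H](C)[C@]3(C)CC[C@@H](C)CCO[Si](C)(C)C(C)(C)C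
F10 | step 16 | 10-hydroxy-1-(phenylselanyl) derivative from F9 (formed in the flask) | COC(=O)[C@@]1(C)CCC([Se]c3ccccc3)C2(O)[C@@H]1CC[C@@H](C)[C@]2(C)CC[C@@H](C)CCO[Si](C)(C)C(C)(C)C
F11 | step 16 | tertiary allylic alcohol: 10-hydroxy-1(2)-ene from 25 | COC(=O)[C@@]1(C)CC=CC2(O)[C@@H]1CC[C@@H](C)[C@]2(C)CC[C@@H](C)CCO[Si](C)(C)C(C)(C)C
F12 | step 7 | methyl (2R)-4-chloro-2-methylbutanoate | COC(=O)[C@H](C)CCCl
F13 | step 7 | (2R)-4-chloro-2-methylbutanal | O=C[C@H](C)CCCl
F14 | step 7 | (3R)-1,1-dibromo-5-chloro-3-methylpent-1-ene | BrC(Br)=C[C@H](C)CCCl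
F15 | step 7 | (3R)-5-chloro-3-methylpent-1-yne | C#C[C@H](C)CCCl
A1 | alternative 1 | bicyclic 1(10),11-diene, methyl (1S,5R,6R,8aS)-5-[(1E,3S)-5-{[tert-butyl(dimethyl)silyl]oxy}-3-methylpent-1-en-1-yl]-1,5,6-trimethyl-1,2,3,5,6,7,8,8a-octahydronaphthalene-1-carboxylate | COC(=O)[C@@]1(C)CCC=C2[C@@H]1CC[C@@H](C)[C@]2(C)/C=C/[C@@H](C)CCO[Si](C)(C)C(C)(C)C
A2 | alternative 2 | δ-lactone malonate: methyl 5-{[tert-butyl(dimethyl)silyl]oxy}-6-{6-[5-(4-methoxybenzyloxy)-3-methylpentyl]-5,6-dimethylcyclohex-1-en-1-yl}-2-oxooxane-3-carboxylate, 5,6-trans on the lactone | COC(=O)C1C[C@H](O[Si](C)(C)C(C)(C)C)[C@H](OC1=O)C2=CCC[C@@H](C)[C@]2(C)CC[C@@H](C)CCOCc3ccc(OC)cc3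
A3 | alternative 2 | bicyclic acid ester: 2-silyloxy-halim-1(10)-ene with CO2Me and CO2H on C4 and a 4-methoxybenzyl ether at C15 | COC(=O)[C@@]1(C(=O)O)C[C@H](O[Si](C)(C)C(C)(C)C)C=C2[C@@H]1CC[C@@H](C)[C@]2(C)CC[C@@H](C)CCOCc3ccc(OC)cc3
A4 | alternative 3 | fused δ-lactone: ring A (C4 ester and methyl, C1=C10) fused at C5–C10 to a lactone with O on C6, (E)-prop-1-enyl on C6 and the silyloxy chain on C9 | COC(=O)[C@@]1(C)CCC=C2[C@@H]1[C@H](/C=C/C)OC(=O)C2CC[C@@H](C)CCO[Si](C)(C)C(C)(C)C
A5 | alternative 3 | bicyclic acid: halima-1(10),6-diene with CO2H on C9, CO2Me on C4 and a silyl ether at C15 | COC(=O)[C@@]1(C)CCC=C2[C@@H]1C=C[C@@H](C)[C@]2(C(=O)O)CC[C@@H](C)CCO[Si](C)(C)C(C)(C)C
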